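**Retrosynthetic overview**
1. Target 18 is cut at the C3 acetate, at the C11–O–aryl ether (Mitsunobu with isofraxidin 16) and at C8=C12 (Wittig on a C8 ketone), which leads back to hydroxymethyl ketone 12.
2. The strategy rests on ring B: quaternary C10 (CH3 cis to H5, cis-decalin) and C9 (bearing C11) are the β- and α-carbons of the C8 carbonyl. The bonds C10–CH3 and C9–C11 are therefore cut together, giving the Δ9(10)-8-octalone 7, MeMgBr 8 and CH2O 9.
3. Enone 7 comes from anisole 4 by Birch reduction, enol ether hydrolysis and conjugation. The methoxy-bearing carbon becomes C8 and C5 is set against C3.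
4. Tetralol 4 comes from 6-methoxy-2-tetralone 1 and MeI 2 by geminal methylation (C4) and Corey–Bakshi–Shibata reduction (C3, the only reagent-controlled centre).
5. Ring order: both carbocycles are already present in 1 and no ring is formed. The arene is dearomatised to ring B and the coumarin arrives intact.

Key step: step 6

Remark: atom labels C1–C12 in the Why lines follow drimane numbering (ring A = C1–C5 and C10, ring B = C5–C10, C11 on C9, C12 on C8). In the target H5, the C10 methyl and C11 lie on one face and the C3 oxygen on the other; isofraxidin is taken as purchasable.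

**Step 1**
Reactants: 1 6-methoxy-2-tetralone; 2 iodomethane
Product: 3 6-methoxy-1,1-dimethyl-3,4-dihydronaphthalen-2(1H)-one
Conditions: KOt-Bu (2.2 equiv), MeI (2.5 equiv), THF, 0 °C → rt
Reagents that add atoms: iodomethane 2, CI
Why: Enolate C-alkylation; 2-tetralones enolise toward the benzylic C1 (aryl-conjugated enolate), so both methyl groups should enter at C1, the future C4, and the stoichiometry limits a third methylation at C3.

**Step 2**
Reactants: 3 6-methoxy-1,1-dimethyl-3,4-dihydronaphthalen-2(1H)-one
Product: 4 (2S)-6-methoxy-1,1-dimethyl-1,2,3,4-tetrahydronaphthalen-2-ol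
Conditions: (R)-1-methyl-3,3-diphenyltetrahydro-1H,3H-pyrrolo[1,2-c][1,3,2]oxazaborole ((R)-Me-CBS, 10 mol%), BH3·SMe2, THF, −20 °C; MeOH, then aqueous work-up
Reagents that add atoms: none
Why: Corey–Bakshi–Shibata reduction; the catalyst–borane complex binds the carbonyl anti to the quaternary C1 (large) and syn to CH2-3 (small), so the (R)-catalyst should deliver hydride to the face that gives the (S)-carbinol, the future C3 stereocentre.

**Step 3**
Reactants: 4 (2S)-6-methoxy-1,1-dimethyl-1,2,3,4-tetrahydronaphthalen-2-ol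
Product: 5 (2S)-6-methoxy-1,1-dimethyl-1,2,3,4,5,8-hexahydronaphthalen-2-ol (used crude)
Conditions: Li, NH3 (l), t-BuOH, THF, −78 → −33 °C; solid NH4Cl
Reagents that add atoms: none
Why: Birch reduction; the anisole ring takes up two electrons and two protons ortho and meta to OMe (C5 and C8 of the tetralin), leaving the enol ether C6=C7 and the tetrasubstituted C4a=C8a alkene, while the lithium alkoxide of the carbinol is inert.

**Step 4**
Reactants: 5 (2S)-6-methoxy-1,1-dimethyl-1,2,3,4,5,8-hexahydronaphthalen-2-ol
Product: 6 (4aR,6S)-6-hydroxy-5,5-dimethyl-4,4a,5,6,7,8-hexahydronaphthalen-2(3H)-one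
Conditions: 3 M HCl, MeOH, rt → 50 °C
Reagents that add atoms: water, O
Why: Acid hydrolysis of the enol ether gives the β,γ-unsaturated ketone, which isomerises through its dienol to the conjugated enone; the proton enters C5 axially and reversibly, so the epimer with the C3 hydroxyl equatorial (H3 and H5 cis) should accumulate as both the kinetic and the thermodynamic product.

**Step 5**
Reactants: 6 (4aR,6S)-6-hydroxy-5,5-dimethyl-4,4a,5,6,7,8-hexahydronaphthalen-2(3H)-one
Product: 7 (4aR,6S)-6-[(tert-butyldimethylsilyl)oxy]-5,5-dimethyl-4,4a,5,6,7,8-hexahydronaphthalen-2(3H)-one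
Conditions: TBSCl, imidazole, 4-(dimethylamino)pyridine (cat.), DMF, 45 °C
Reagents that add atoms: tert-butyldimethylsilyl chloride, CC(C)(C)[Si](C)(C)Cl
Why: Silylation of a hindered secondary alcohol with nucleophilic catalysis; the conditions are too weakly basic to deconjugate the enone or disturb C5.

**Step 6**
Reactants: 7 (4aR,6S)-6-[(tert-butyldimethylsilyl)oxy]-5,5-dimethyl-4,4a,5,6,7,8-hexahydronaphthalen-2(3H)-one; 8 methylmagnesium bromide; 9 formaldehyde (monomeric gas from cracked paraformaldehyde)
Product: 12 (1R,4aR,6S,8aR)-6-[(tert-butyldimethylsilyl)oxy]-1-(hydroxymethyl)-5,5,8a-trimethyloctahydronaphthalen-2(1H)-one (cis-fused), via trimethylsilyl enol ether 10 (not isolated), via lithium enolate 11 (not isolated)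
Conditions: MeMgBr (1.5 equiv), CuBr·SMe2 (10 mol%), Me3SiCl (2 equiv), HMPA (2 equiv), THF, −78 → −40 °C; MeLi (excess over residual Me3SiCl), −40 → 0 °C; CH2O (g), −78 °C; aq NH4Cl
Reagents that add atoms: methylmagnesium bromide 8, C[Mg]Br; formaldehyde 9, C=O
Why: A methylcopper species formed from MeMgBr and catalytic CuBr·SMe2 transfers methyl to the β-carbon C10 while Me3SiCl accelerates the addition and captures the C8 enolate as silyl enol ether 10; MeLi then cleaves the O–Si bond to the regiodefined lithium enolate 11, which adds through C9 to monomeric formaldehyde. The closest known reaction types are the chlorosilane-accelerated copper-catalysed Grignard conjugate addition to β,β-disubstituted cyclohexenones and 1(9)-octal-2-ones, enolate regeneration from a silyl enol ether, and enolate hydroxymethylation; no ring is closed. C10 is substrate-controlled: the face anti to H5 carries the axial C4 methyl, which would be 1,3-diaxial to the incoming group, so methyl should enter on the H5 face and the decalin becomes cis-fused. C9 is also substrate-controlled: in the cis-decalin enolate ring A and its axial C4 methyl cover the concave face, so formaldehyde should be taken up on the convex face, cis to the new methyl, giving the equatorial and more stable hydroxymethyl epimer. The step needs 1,4- over 1,2-addition (copper and Me3SiCl), reaction at C9 and not C7 (fixed by the position of the enol ether double bond) and a single hydroxymethylation (C9 keeps one hydrogen, and low temperature with a short contact time suppresses proton transfer to C7).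

**Step 7**
Reactants: 12 (1R,4aR,6S,8aR)-6-[(tert-butyldimethylsilyl)oxy]-1-(hydroxymethyl)-5,5,8a-trimethyloctahydronaphthalen-2(1H)-one
Product: 13 (1R,4aR,6S,8aR)-6-[(tert-butyldimethylsilyl)oxy]-1-{[(tert-butyldimethylsilyl)oxy]methyl}-5,5,8a-trimethyloctahydronaphthalen-2(1H)-one
Conditions: TBSCl, imidazole, CH2Cl2, 0 °C → rt
Reagents that add atoms: tert-butyldimethylsilyl chloride, CC(C)(C)[Si](C)(C)Cl
Why: Silylation of the primary alcohol under near-neutral conditions, so that the β-hydroxy ketone neither dehydrates nor loses formaldehyde by retro-aldol in the basic olefination that follows.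

**Step 8**
Reactants: 13 (1R,4aR,6S,8aR)-6-[(tert-butyldimethylsilyl)oxy]-1-{[(tert-butyldimethylsilyl)oxy]methyl}-5,5,8a-trimethyloctahydronaphthalen-2(1H)-one
Product: 14 (2S,4aR,5R,8aR)-2-[(tert-butyldimethylsilyl)oxy]-5-{[(tert-butyldimethylsilyl)oxy]methyl}-1,1,4a-trimethyl-6-methylidenedecahydronaphthalene
Conditions: Ph3PCH3Br, KOt-Bu, toluene, rt → 80 °C
Reagents that add atoms: methyltriphenylphosphonium bromide, C[P+](c1ccccc1)(c1ccccc1)c1ccccc1.[Br-]
Why: Wittig methylenation with the lithium-free ylide at elevated temperature, the usual way to methylenate hindered α-branched cyclohexanones; C9 already holds its more stable configuration, so reversible enolisation should not change it, and silyloxide is a poor leaving group for β-elimination.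

**Step 9**
Reactants: 14 (2S,4aR,5R,8aR)-2-[(tert-butyldimethylsilyl)oxy]-5-{[(tert-butyldimethylsilyl)oxy]methyl}-1,1,4a-trimethyl-6-methylidenedecahydronaphthalene
Product: 15 (2S,4aR,5R,8aR)-5-(hydroxymethyl)-1,1,4a-trimethyl-6-methylidenedecahydronaphthalen-2-ol
Conditions: Bu4NF, THF, rt → 60 °C; H2O
Reagents that add atoms: none
Why: Fluoride-induced cleavage of both silyl ethers (the neopentyl C3 ether needs heating); the non-acidic conditions keep the 1,1-disubstituted alkene exocyclic.

**Step 10**
Reactants: 15 (2S,4aR,5R,8aR)-5-(hydroxymethyl)-1,1,4a-trimethyl-6-methylidenedecahydronaphthalen-2-ol; 16 isofraxidin (7-hydroxy-6,8-dimethoxycoumarin)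
Product: 17 7-{[(1R,4aR,6S,8aR)-6-hydroxy-5,5,8a-trimethyl-2-methylidenedecahydronaphthalen-1-yl]methoxy}-6,8-dimethoxy-2H-chromen-2-one
Conditions: PPh3, diisopropyl azodicarboxylate, THF, 0 °C → rt
Reagents that add atoms: isofraxidin 16, COc1cc2ccc(=O)oc2c(OC)c1O
Why: Mitsunobu etherification; the acidic phenol protonates the betaine and its phenoxide displaces the C11 alkoxyphosphonium ion in an SN2 step at CH2, while the secondary, neopentyl C3 carbinol cannot be displaced and is returned unchanged, so no stereocentre is touched.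

**Step 11**
Reactants: 17 7-{[(1R,4aR,6S,8aR)-6-hydroxy-5,5,8a-trimethyl-2-methylidenedecahydronaphthalen-1-yl]methoxy}-6,8-dimethoxy-2H-chromen-2-one
Product: 18 (2S,4aR,5R,8aR)-5-{[(6,8-dimethoxy-2-oxo-2H-chromen-7-yl)oxy]methyl}-1,1,4a-trimethyl-6-methylidenedecahydronaphthalen-2-yl acetate (CNP0270939.1)
Conditions: Ac2O, pyridine, 4-(dimethylamino)pyridine (cat.), CH2Cl2, rt
Reagents that add atoms: acetic anhydride, CC(=O)OC(C)=O
Why: Acylation of the remaining secondary alcohol under nucleophilic catalysis; the aryl ether, the lactone and the alkene are inert and the C3 configuration is retained.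

**Compound list**
1 | 6-methoxy-2-tetralone | COc1ccc2c(c1)CCC(=O)C2 | starting material
2 | iodomethane | CI | starting material
3 | 6-methoxy-1,1-dimethyl-3,4-dihydronaphthalen-2(1H)-one | COc1ccc2c(c1)CCC(=O)C2(C)C | intermediate
4 | (2S)-6-methoxy-1,1-dimethyl-1,2,3,4-tetrahydronaphthalen-2-ol | COc1ccc2c(c1)CC[C@H](O)C2(C)C | intermediate
5 | (2S)-6-methoxy-1,1-dimethyl-1,2,3,4,5,8-hexahydronaphthalen-2-ol | COC1=CCC2=C(C1)CC[C@H](O)C2(C)C | intermediate
6 | (4aR,6S)-6-hydroxy-5,5-dimethyl-4,4a,5,6,7,8-hexahydronaphthalen-2(3H)-one | O=C1CC[C@H]2C(C)(C)[C@@H](O)CCC2=C1 | intermediate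
7 | (4aR,6S)-6-[(tert-butyldimethylsilyl)oxy]-5,5-dimethyl-4,4a,5,6,7,8-hexahydronaphthalen-2(3H)-one | O=C1CC[C@H]2C(C)(C)[C@@H](O[Si](C)(C)C(C)(C)C)CCC2=C1 | intermediate
8 | methylmagnesium bromide | C[Mg]Br | starting material
9 | formaldehyde | C=O | starting material
10 | trimethylsilyl enol ether of the cis-fused 10-methyl-8-ketone, {[(4aR,6S,8aR)-6-[(tert-butyldimethylsilyl)oxy]-5,5,8a-trimethyl-3,4,4a,5,6,7,8,8a-octahydronaphthalen-2-yl]oxy}trimethylsilane | C[Si](C)(C)OC=1CC[C@H]2C(C)(C)[C@@H](O[Si](C)(C)C(C)(C)C)CC[C@@]2(C)C=1 | intermediate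
11 | lithium enolate corresponding to 10 | [Li+].[O-]C=1CC[C@H]2C(C)(C)[C@@H](O[Si](C)(C)C(C)(C)C)CC[C@@]2(C)C=1 | intermediate
12 | (1R,4aR,6S,8aR)-6-[(tert-butyldimethylsilyl)oxy]-1-(hydroxymethyl)-5,5,8a-trimethyloctahydronaphthalen-2(1H)-one | O=C1CC[C@H]2C(C)(C)[C@@H](O[Si](C)(C)C(C)(C)C)CC[C@@]2(C)[C@@H]1CO | intermediate
13 | (1R,4aR,6S,8aR)-6-[(tert-butyldimethylsilyl)oxy]-1-{[(tert-butyldimethylsilyl)oxy]methyl}-5,5,8a-trimethyloctahydronaphthalen-2(1H)-one | O=C1CC[C@H]2C(C)(C)[C@@H](O[Si](C)(C)C(C)(C)C)CC[C@@]2(C)[C@@H]1CO[Si](C)(C)C(C)(C)C | intermediate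
14 | (2S,4aR,5R,8aR)-2-[(tert-butyldimethylsilyl)oxy]-5-{[(tert-butyldimethylsilyl)oxy]methyl}-1,1,4a-trimethyl-6-methylidenedecahydronaphthalene | C=C1CC[C@H]2C(C)(C)[C@@H](O[Si](C)(C)C(C)(C)C)CC[C@@]2(C)[C@@H]1CO[Si](C)(C)C(C)(C)C | intermediate
15 | (2S,4aR,5R,8aR)-5-(hydroxymethyl)-1,1,4a-trimethyl-6-methylidenedecahydronaphthalen-2-ol | C=C1CC[C@H]2C(C)(C)[C@@H](O)CC[C@@]2(C)[C@@H]1CO | intermediate
16 | isofraxidin (7-hydroxy-6,8-dimethoxycoumarin) | COc1cc2ccc(=O)oc2c(OC)c1O | starting material
17 | 7-{[(1R,4aR,6S,8aR)-6-hydroxy-5,5,8a-trimethyl-2-methylidenedecahydronaphthalen-1-yl]methoxy}-6,8-dimethoxy-2H-chromen-2-one | C=C1CC[C@H]2C(C)(C)[C@@H](O)CC[C@@]2(C)[C@@H]1COc1c(OC)cc2ccc(=O)oc2c1OC | intermediate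
18 | (2S,4aR,5R,8aR)-5-{[(6,8-dimethoxy-2-oxo-2H-chromen-7-yl)oxy]methyl}-1,1,4a-trimethyl-6-methylidenedecahydronaphthalen-2-yl acetate | C=C1CC[C@H]2C(C)(C)[C@@H](OC(C)=O)CC[C@@]2(C)[C@@H]1COc1c(OC)cc2ccc(=O)oc2c1OC | target

**Total step count:** 11. **Longest linear sequence:** 11 steps (1 → 18; 16 is used as purchased).

**Steps most likely to fail**

Step 6. The lithium enolate may be lost to proton transfer or O-attack, or formaldehyde may polymerise before it is captured at the hindered C9, and the aldol may dehydrate on work-up. The fallback sets out from 7: the copper-catalysed addition is run as before but without MeLi, and silyl enol ether 10 is isolated by a cold NaHCO3/pentane work-up. Compound 10 is then stirred with aqueous formaldehyde and Yb(OTf)3 (10 mol%) in THF/H2O at rt, a Lewis-acid-catalysed Mukaiyama-type hydroxymethylation that needs neither a strong base nor gaseous formaldehyde, and the route is rejoined at 12. This fallback makes no compound outside the list (F0).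

Step 10. Etherification may stall because a β-branched primary alcohol meets a phenol flanked by two methoxy groups, and the activated alcohol may instead eliminate toward the 8(12),9(11)-diene. The fallback sets out from 15: TsCl in pyridine at 0 °C should sulfonylate only the primary hydroxyl, giving [(1R,4aR,6S,8aR)-6-hydroxy-5,5,8a-trimethyl-2-methylidenedecahydronaphthalen-1-yl]methyl 4-methylbenzenesulfonate F1. The weakly basic caesium phenoxide of 16 (Cs2CO3, DMF, 60 °C) then displaces the sulfonate in a Williamson etherification, and the route is rejoined at 17.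

Step 8. The basic ylide may enolise the hindered ketone faster than it adds, or trigger loss of silyloxide from C11. The fallback sets out from 13: Me3SiCH2Li with anhydrous CeCl3 in THF at −78 °C, a weakly basic organocerium addition, should give (1R,4aR,6S,8aR)-6-[(tert-butyldimethylsilyl)oxy]-1-{[(tert-butyldimethylsilyl)oxy]methyl}-5,5,8a-trimethyl-2-[(trimethylsilyl)methyl]decahydronaphthalen-2-ol F2 as a mixture of C8 epimers. KH in THF then effects the Peterson elimination of either epimer, and the route is rejoined at 14.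

**Further compounds**
F0 | step 6 | none | none
F1 | step 10 | [(1R,4aR,6S,8aR)-6-hydroxy-5,5,8a-trimethyl-2-methylidenedecahydronaphthalen-1-yl]methyl 4-methylbenzenesulfonate | C=C1CC[C@H]2C(C)(C)[C@@H](O)CC[C@@]2(C)[C@@H]1COS(=O)(=O)c1ccc(C)cc1
F2 | step 8 | (1R,4aR,6S,8aR)-6-[(tert-butyldimethylsilyl)oxy]-1-{[(tert-butyldimethylsilyl)oxy]methyl}-5,5,8a-trimethyl-2-[(trimethylsilyl)methyl]decahydronaphthalen-2-ol (C8 epimers) | OC1(C[Si](C)(C)C)CC[C@H]2C(C)(C)[C@@H](O[Si](C)(C)C(C)(C)C)CC[C@@]2(C)[C@@H]1CO[Si](C)(C)C(C)(C)C
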